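What I wanted from this flask was a leftover: the Q and J still unlinked at the asked time, with D as the rest of the charge.

    Q ⇌ J (K1 = 1.1, k1 = 0.0378 s⁻¹)
    Q + L → D + G (k2 = 184 M⁻¹ s⁻¹)
    X ⇌ L, rate k3*(csat - [L]) (k3 = 0.498 s⁻¹, csat = 0.21 mM)

Q 0.0020 M; X 0.21 mM (held); time 1.5 min

- which holds at 1.5 min: what has brought the reaction to rest, or that it has not come to rest (it is still moving / forward and back rates have come level / all of Q has reacted)
- share of the Q used up at 1.5 min
- D at 1.5 min, in percent of the Q charged

- at the start none of L is dissolved
- what has gone from Q into another species counts as reacted, even if it can come back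
- the reaction counts as stopped when no species that holds the Q changes by six tenths of a point or more over the second half of the time
- run time (flask): 1.5 min

I froze dissolved L, taking Q at a quarter of the charge, where L loses 0.0920 s⁻¹ to Q, less than the transfer coefficient 0.498 s⁻¹. Balancing supply against that loss gave L* = 0.177 mM, and so a pseudo-first-order constant for Q going to D, k* = 0.0326 s⁻¹.

I then set four first-order constants in a column: Q to J 0.0378 s⁻¹, J to Q 0.0344 s⁻¹, Q to D 0.0326 s⁻¹, gas into solution 0.498 s⁻¹. The last row stands above the others, which is why L may be frozen. The second and third rows are level, so neither exchange nor linking can be treated as the quick one, and I kept both.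

The two-pool system then has a fast rate 0.0927 s⁻¹ and the frozen-L slow rate, the rate at which the unlinked pool decays with L held at L* once the fast mode has died away, λ = 0.01209 s⁻¹. The slow mode carries 27.6% of Q, and J has amplitude 0.469 of the charge.

At 1.5 min this left Q 9.32% and J 15.8%, so D 74.9%. Q averaged a quarter of the charge over the run, as assumed. In this reckoning the slow mode still fell to 0.580 of itself over the second half, so I expected the flask to be still moving.

The forecast said it is still moving, 89.5% used up and D 73%, with the decay of Q and J “leaving roughly a quarter of the charge”, its D lying lower than mine.

The flask gave it is still moving, 90.0% used up and D 72.5%. L read 1.83 × 10⁻⁴ M at 0.750 min, close to L*, but 1.40 × 10⁻⁴ M at 0.150 min, lower than L*. I put the same constants, λ among them, on the neighbouring flask, the same charge left until 40 s. There the reckoning gave Q 18.8% and D 53.4%. That neighbouring flask held Q 21.5% and D 47.2%.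

The numbers of this flask are invented, and the outcome is calculated.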